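**Plan**

1. Locants: C1 = quaternary oxirane carbon (carries C7H2–OBz), C2 = CH–OBz, C3 = CH–OH, C4=C5 = olefin, C6 = oxirane CH. Retrosynthetically the C3 hydroxyl is first masked as a trifluoroacetate; then the oxirane O–C6 bond and the C3–O bond are cut in one operation.
2. Feature used: the oxirane oxygen on C6 and the oxygen on C3 lie on one face at the two ends of the C4=C5 olefin (a cis-1,4-dioxygenated 2-ene). That oxirane oxygen already sits on C1 next to C6, so the pair maps onto a C3=C4–C5=C6 diene carrying a tertiary C1 hydroxyl.
3. Forward: the carbocycle is the ring of benzoic acid, dearomatised by whole-cell ipso,ortho-dihydroxylation. The carboxyl is reduced to C7, C7–O and C2–O are benzoylated, and the oxirane (the only ring made) closes in the palladium step, followed by unmasking of C3–OH.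
4. Stereochemistry: C1 and C2 come from the enzyme (C1 kept, C2 inverted by Mitsunobu benzoylation). C3 and C6 come from the anti/anti palladium addition, relayed from C1 through the one-atom tether.

Key step: step 6

**Remarks**

- The locants C1–C7 above are used for every compound; α is the face of the C1 oxygen, β the face of C7.
- Assumption: the Ralstonia eutropha B9 diol acid is the (1S,2R) enantiomer (both hydroxyls α), which already has the C1 configuration of the target; the strain is taken as obtainable from a culture collection.
- In step 1 the two hydrogens come from cellular NADH, treated as a regenerated cofactor.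
- Complex 8 is written in SMILES as its C6-bound η1 form.

**Route**

Step 1
Reactants: 1 benzoic acid
Product: 2 (1S,2R)-1,2-dihydroxycyclohexa-3,5-diene-1-carboxylic acid
Conditions: Ralstonia eutropha B9 whole cells, fructose, air, phosphate buffer pH 7, 30 °C; then pH 3, EtOAc extraction
Reagents that add atoms: dioxygen, O=O
Why: Benzoate 1,2-dioxygenase adds both atoms of O2 to the ipso and ortho carbons from one face (enzymatic arene cis-dihydroxylation) and the mutant cannot dehydrogenate the product, so the enzyme sets C1 and C2 with both hydroxyls α and the acid accumulates.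

Step 2
Reactants: 2 (1S,2R)-1,2-dihydroxycyclohexa-3,5-diene-1-carboxylic acid
Product: 3 methyl (1S,2R)-1,2-dihydroxycyclohexa-3,5-diene-1-carboxylate
Conditions: MeI, KHCO3, DMF, 20 °C
Reagents that add atoms: iodomethane, CI
Why: O-Alkylation of the carboxylate with MeI under weakly basic conditions (carboxylate SN2 esterification) leaves the hydroxyls and the diene alone and avoids the acid that would dehydrate the diene diol to an arene.

Step 3
Reactants: 3 methyl (1S,2R)-1,2-dihydroxycyclohexa-3,5-diene-1-carboxylate
Product: 4 (1R,2R)-1-(hydroxymethyl)cyclohexa-3,5-diene-1,2-diol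
Conditions: NaBH4, EtOH, 0 → 20 °C; acetone quench
Reagents that add atoms: none
Why: NaBH4 reduction of an α-hydroxy ester, accelerated by alkoxyborohydride formation at the neighbouring hydroxyls, gives the primary alcohol C7 without touching the diene (not conjugated to the ester) or either stereocentre.

Step 4
Reactants: 4 (1R,2R)-1-(hydroxymethyl)cyclohexa-3,5-diene-1,2-diol; 5 benzoyl chloride
Product: 6 [(1R,6R)-1,6-dihydroxycyclohexa-2,4-dien-1-yl]methyl benzoate
Conditions: BzCl (1.05 equiv), pyridine, CH2Cl2, −40 °C
Reagents that add atoms: benzoyl chloride (5), O=C(Cl)c1ccccc1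
Why: Kinetically selective acylation (pyridine-mediated esterification with one equivalent of acid chloride at low temperature) should esterify the primary C7 hydroxyl ahead of the secondary C2 hydroxyl, which is flanked by the quaternary C1, while the tertiary C1 hydroxyl does not react.

Step 5
Reactants: 6 [(1R,6R)-1,6-dihydroxycyclohexa-2,4-dien-1-yl]methyl benzoate; 1 benzoic acid
Product: 7 [(1R,6S)-6-(benzoyloxy)-1-hydroxycyclohexa-2,4-dien-1-yl]methyl benzoate (C1–OH α, C2–OBz β)
Conditions: PPh3, DIAD, BzOH, THF, 0 → 20 °C
Reagents that add atoms: benzoic acid (1), OC(=O)c1ccccc1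
Why: Mitsunobu reaction: the secondary C2 hydroxyl is activated as its alkoxyphosphonium ion and displaced by benzoate with inversion (SN2), placing the C2 benzoate β and trans to the C1 hydroxyl, while the tertiary C1 hydroxyl is not activated, cannot close an arene oxide because it is cis to the leaving group, and C1 has no hydrogen for elimination to an arene.

Step 6
Reactants: 7 [(1R,6S)-6-(benzoyloxy)-1-hydroxycyclohexa-2,4-dien-1-yl]methyl benzoate
Product: 9 [(1S,2S,3R,6S)-2-(benzoyloxy)-3-(trifluoroacetoxy)-7-oxabicyclo[4.1.0]hept-4-en-1-yl]methyl benzoate, via C4–C6 η3-allylpalladium chloride complex 8 (not isolated)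
Conditions: Pd(O2CCF3)2 (10 mol %), LiCl (25 mol %), p-benzoquinone (1.5 equiv), CF3CO2H (1.5 equiv), LiO2CCF3 (2 equiv), acetone, 0 → 20 °C
Reagents that add atoms: trifluoroacetic acid, OC(=O)C(F)(F)F
Why: Proposed new method: divalent palladium binds the C3–C6 diene reversibly and reacts on through its β-face complex, trifluoroacetate attacks C3 from the α face anti to the metal, and the resulting η3-allyl complex 8 (C4–C6), made electrophilic by coordinated benzoquinone, is attacked at C6 by the pseudoaxial C1 hydroxyl, again anti to palladium, which closes the oxirane, leaves the C4=C5 olefin and releases zerovalent palladium that benzoquinone and acid reoxidise. The closest known reaction type is the palladium-catalysed, benzoquinone-driven cis-1,4-diacyloxylation and intramolecular 1,4-acyloxy-alkoxylation of cyclic 1,3-dienes, where the tethered alcohol has so far closed only five- and six-membered ethers; an oxirane at an allyl terminus is untested because zerovalent palladium normally opens vinyl epoxides, so the step depends on benzoquinone removing zerovalent palladium irreversibly. The oxirane closes in the 3-exo mode, by backside displacement at the C6 allyl terminus. C6 is fixed by the one-atom tether, which allows only a cis-fused oxirane on the face of the C1 oxygen, and C3 by anti attack on the same palladium face, so both new oxygens end up α, cis to each other across the ring and trans to the C2 benzoate. The step needs the external carboxylate at C3 rather than C6, the hydroxyl at C6 rather than C4, and anti/anti addition: C6 is screened from intermolecular attack by the quaternary C1, the β face of C3 is covered by the C2 benzoate while its α face is open, closure to C4 would need a boat and a strained 7-oxanorbornene, and chloride on palladium suppresses inner-sphere (syn) carboxylate delivery; Pd(O2CCF3)2 is used so that trifluoroacetate is the only carboxylate present.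

Step 7
Reactants: 9 [(1S,2S,3R,6S)-2-(benzoyloxy)-3-(trifluoroacetoxy)-7-oxabicyclo[4.1.0]hept-4-en-1-yl]methyl benzoate
Product: 10 [(1S,2S,3R,6S)-2-(benzoyloxy)-3-hydroxy-7-oxabicyclo[4.1.0]hept-4-en-1-yl]methyl benzoate
Conditions: NaHCO3 (0.2 equiv), MeOH, 0 °C, short reaction time
Reagents that add atoms: none
Why: Trifluoroacetates undergo base-catalysed transesterification with methanol far faster than benzoates, so bicarbonate in cold methanol should free the C3 hydroxyl with retention (acyl–oxygen cleavage) while both benzoates, the oxirane and the olefin persist.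

**Compound list**

1 | benzoic acid | OC(=O)c1ccccc1 | starting material
2 | (1S,2R)-1,2-dihydroxycyclohexa-3,5-diene-1-carboxylic acid (hydroxyls cis, both α) | OC(=O)[C@]1(O)C=CC=C[C@H]1O | intermediate
3 | methyl (1S,2R)-1,2-dihydroxycyclohexa-3,5-diene-1-carboxylate | COC(=O)[C@]1(O)C=CC=C[C@H]1O | intermediate
4 | (1R,2R)-1-(hydroxymethyl)cyclohexa-3,5-diene-1,2-diol | OC[C@]1(O)C=CC=C[C@H]1O | intermediate
5 | benzoyl chloride | O=C(Cl)c1ccccc1 | starting material
6 | [(1R,6R)-1,6-dihydroxycyclohexa-2,4-dien-1-yl]methyl benzoate (C1–OH and C2–OH cis, α) | O=C(OC[C@]1(O)C=CC=C[C@H]1O)c1ccccc1 | intermediate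
7 | [(1R,6S)-6-(benzoyloxy)-1-hydroxycyclohexa-2,4-dien-1-yl]methyl benzoate (C1–OH α, C2–OBz β, trans) | O=C(OC[C@]1(O)C=CC=C[C@@H]1OC(=O)c1ccccc1)c1ccccc1 | intermediate
8 | chloropalladium η3-allyl complex over C4–C6 (palladium β) of the C3 α-trifluoroacetate, drawn as the C6-bound η1 form | O=C(OC[C@]1(O)[C@H]([Pd]Cl)C=C[C@@H](OC(=O)C(F)(F)F)[C@@H]1OC(=O)c1ccccc1)c1ccccc1 | intermediate
9 | [(1S,2S,3R,6S)-2-(benzoyloxy)-3-(trifluoroacetoxy)-7-oxabicyclo[4.1.0]hept-4-en-1-yl]methyl benzoate | O=C(OC[C@]12O[C@H]1C=C[C@@H](OC(=O)C(F)(F)F)[C@@H]2OC(=O)c1ccccc1)c1ccccc1 | intermediate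
10 | [(1S,2S,3R,6S)-2-(benzoyloxy)-3-hydroxy-7-oxabicyclo[4.1.0]hept-4-en-1-yl]methyl benzoate | O=C(OC[C@]12O[C@H]1C=C[C@@H](O)[C@@H]2OC(=O)c1ccccc1)c1ccccc1 | target

**Totals**

Total step count: 7. Longest linear sequence: 7 steps (from benzoic acid 1).

**Steps most likely to fail**

Step 6 (proposed new method). Oxirane closure at the allylpalladium terminus may lose to 1,4-bis(trifluoroacetoxylation), to closure at C4, to β-hydride loss, or to reaction through the α-face palladium complex. The fallback uses known chemistry, sets out from 7 and comes back at 10.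
- Dye-sensitised photooxygenation of 7 (O2, tetraphenylporphyrin, visible light, CH2Cl2, 0 °C) should add singlet oxygen across C3/C6 on the less hindered α face and give the α-face 3,6-endoperoxide F1.
- Kornblum–DeLaMare rearrangement with Et3N, with removal of H6, should give the 6-oxo-3α-hydroxy-4-ene (hydroxy enone) F2. The C3 oxygen is then already α.
- Silylation (Et3SiCl, imidazole, DMF, 0 °C) should give the C3 triethylsilyl ether F3.
- Hydroxyl-directed reduction with Me4NBH(OAc)3 (MeCN/AcOH, −20 °C) should deliver hydride to C6 from the face of the C1 hydroxyl and give the trans-1,6-diol (C6–OH β) F4.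
- Mitsunobu cyclodehydration (PPh3, DIAD, THF) should activate the secondary C6 hydroxyl, and the C1 oxygen should displace it with inversion to give the α-oxirane silyl ether F5.
- Pyridine-buffered HF·pyridine in THF at 0 °C should then give 10.

Step 5. Allylic transposition of the activated C2 oxygen (SN2′ capture at C4), or no displacement at the carbinol next to the quaternary centre, would erode the inversion. The fallback replaces the external nucleophile by internal delivery; it sets out from 6 and comes back at 7.
- Tf2O and 2,6-lutidine in CH2Cl2 at −78 °C should convert the C2 hydroxyl into the C2 triflate F6.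
- The triflate should be displaced at once, from the β face only, by the carbonyl oxygen of the C7 benzoate, giving the cis-fused 2-phenyl-1,3-dioxan-2-ylium ion with inverted C2, F7.
- Quenching with aqueous NaHCO3 should hydrolyse the cation to a mixture of the C2-inverted hydroxy esters: the C2 benzoate with free C7 hydroxyl F8 and the C7 benzoate with free β C2 hydroxyl F9.
- Benzoylation of the mixture with 5 (pyridine, CH2Cl2, 0 °C; the tertiary hydroxyl stays free) should converge on 7.

Step 4. Acylation may spill over to the secondary C2 hydroxyl, giving a mixture of mono- and dibenzoates. The fallback switches to enzymatic acyl transfer; it sets out from 4 and comes back at 6. Candida antarctica lipase B with vinyl benzoate in tert-butyl methyl ether/THF at 30 °C should acylate only the primary hydroxyl. No new compound is involved.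

**Further compounds**

F1 | step 6 | α-face 3,6-endoperoxide of 7 (2,3-dioxabicyclo[2.2.2]oct-7-ene; C1–OH α, C2–OBz β) | O=C(OC[C@]1(O)[C@@H]2C=C[C@@H](OO2)[C@@H]1OC(=O)c1ccccc1)c1ccccc1
F2 | step 6 | 6-oxo-3α-hydroxy-4-ene (hydroxy enone; C1–OH α, C2–OBz β) | O=C(OC[C@]1(O)C(=O)C=C[C@@H](O)[C@@H]1OC(=O)c1ccccc1)c1ccccc1
F3 | step 6 | C3 triethylsilyl ether of F2 | O=C(OC[C@]1(O)C(=O)C=C[C@@H](O[Si](CC)(CC)CC)[C@@H]1OC(=O)c1ccccc1)c1ccccc1
F4 | step 6 | trans-1,6-diol (C1–OH α, C6–OH β) with C3 α-triethylsilyloxy | O=C(OC[C@]1(O)[C@H](O)C=C[C@@H](O[Si](CC)(CC)CC)[C@@H]1OC(=O)c1ccccc1)c1ccccc1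
F5 | step 6 | C3 triethylsilyl ether of 10 (α-oxirane) | O=C(OC[C@]12O[C@H]1C=C[C@@H](O[Si](CC)(CC)CC)[C@@H]2OC(=O)c1ccccc1)c1ccccc1
F6 | step 5 | C2 α-triflate of 6 | O=C(OC[C@]1(O)C=CC=C[C@H]1OS(=O)(=O)C(F)(F)F)c1ccccc1
F7 | step 5 | cis-fused 2-phenyl-1,3-dioxan-2-ylium ion bridging C7–O and C2–O (C2–O β, C1–OH α) | O[C@]12COC(c3ccccc3)=[O+][C@H]1C=CC=C2
F8 | step 5 | C2 β-benzoate with free C7 and C1 hydroxyls | OC[C@]1(O)C=CC=C[C@@H]1OC(=O)c1ccccc1
F9 | step 5 | C7 benzoate with free β C2 hydroxyl (C2 epimer of 6) | O=C(OC[C@]1(O)C=CC=C[C@@H]1O)c1ccccc1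
F0 | step 4 | none | none
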